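# Total synthesis proposal for CNP0106709.2 by anionic oxy-Cope ring expansion of a carvone-derived cyclohexenol

## The problem

CNP0106709.2 is a germacranolide. A ten-membered carbocycle (C1–C10) is trans-fused at C6–C7 to an α-methylene-γ-butyrolactone (O–C12(=O)–C11=C13). It carries a C1 ketone, a cis C4=C5 alkene with methyl C15, a tiglate on C8 and hydroxyls on C3, C9 and C10 (tertiary, methyl C14). The configuration is 3S,6R,7S,8S,9S,10S.

A ten-membered ring is the least favourable size for end-to-end closure. The ring should therefore be made by a process that needs no high dilution and that has the cis alkene fixed beforehand.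

The stereocentres form a contiguous C6–C10 block and an isolated C3. C7 can control C6 and C8 while all three sit on a six-membered ring. C8 can pass its configuration to C10 through an ordered transition state. C9 and the C8 oxygen can then be added across an alkene between them. C3 must be set on the macrocycle, where the only nearby handle is an oxygen on C1.

Four functions will not survive rough treatment:
- the α-methylene lactone (hydride, organometallics, amines and thiols add to it);
- the C1-keto/C3-hydroxy aldol pair (dehydration, retro-aldol);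
- the tertiary α-ketol at C10/C1;
- the tiglate beside a free C9 hydroxyl (acyl migration under base).

They have to appear late, and the last steps must be mild and not basic.

The feature that opens the route is the arc C3–C4(C15)=C5–C6–C7–C8. With its cis alkene, the C6 oxygen and the three-carbon branch on C7, it is a carvone ring. C1–C10 is the bond that forms when a cyclohexenol with alkenyl groups on C3 (the carbinol) and C8 undergoes an oxy-Cope shift with cleavage of C3–C8.

## Retrosynthesis

**Lactone C12–O6.** The lactone of target 45 is opened to tetraol 42 by cutting the acyl C12–O6 bond and lowering C12 to the alcohol. Carrying a finished α-methylene lactone through the route would expose it to every hydride and organometallic step. Tetraol 42 holds only alcohols, a ketone and the tiglate. The forward step must oxidise the primary allylic alcohol in the presence of two secondary ones and let the C6 hydroxyl capture the aldehyde.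

**Tiglate C8–O and the C9 oxygen.** Desilylation relates 42 to tiglate 41. Both oxygens of 41 are traced to one alkene: the C8–O bond is cut to tiglic acid 40 and epoxy ketone 39. Epoxide 39 comes from epoxy diol 38 and this from E-alkene diol 37. Bringing in the tiglate as the nucleophile avoids selective acylation of a polyol. The tertiary C10 hydroxyl serves twice, first to direct the epoxidation and then to steer the acid to C8. The forward reactions must deliver oxygen to one face of C8=C9 and invert C8.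

**C1/C3 oxidation pattern.** The C1 ketone and C3 carbinol of 37 are exchanged for the C1 ether and C3 ketone of enone 34, by way of silyl ether 36 and allylic alcohol 35. The two positions are told apart by oxidation level and not by protecting groups alone. The 4-methoxybenzyl ether on C1 and the (4-methoxybenzyloxy)methyl ether on C10 leave in one oxidative step. The C3 reduction must give the 3S alcohol.

**Ring bond C1–C10 (key disconnection).** Enone 34 is cut at C1–C10 and C3–C8 is re-formed, giving cyclohexenol 31. Cuts at C8–C9, C5–C6 or C6–C7 would close the ring end to end from an acyclic chain carrying four or five stereocentres. The C1–C10 cut turns the macrocycle into a six-membered ring whose four stereocentres all derive from the single centre of carvone. It also supplies C10 by chirality transfer, the oxygens on C1 and C10 through two enol ethers, and the E C8=C9 alkene for later oxygenation. The forward step needs a chair transition state with both ring bonds pseudo-equatorial.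

**C2–C3 and the enol ether O–C bond.** Carbinol 31 is cut at the enol ether O–CH2 bond to chloromethyl ether 11 and silyl enol ether 29. Carbinol 29 is cut at C2–C3 to ketone 26 and vinyl iodide 8. A β-oxygenated vinyl nucleophile brings C1 in already oxygenated. Changing the enol ether from silyl to alkyl after the addition keeps a free ketone enolate away from the C3 carbonyl. The addition must come from the face opposite the C8 substituent.

**C8–C9 and the C10 oxygen.** Ketone 26 goes back through 1,4-diketone 25 and allyl ketone 24 to enone 21 and allyl bromide 22, cutting C8–C9. Allylation followed by Wacker oxidation is the most reliable way to put a 2-oxopropyl group on the α′ carbon of a cyclohexenone. The methyl ketone then gives the Z enol ether under thermodynamic control. The alkylation must be trans to the C7 branch.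

**C6–O and C12–O.** Enone 21 is simplified through hydroxy enone 20 and dienol ether 16 to silyl ether 14 (C6–O cut). Ether 14 goes back to hydroxycarvone 13 and (S)-carvone 12 (C12–O cut). Both oxygens are placed on the intact terpene, where the C7 substituent shields one face of the diene. Carvone has the C7 configuration of the target.

**Reagents.** Vinyl iodide 8 is cut at the O–vinyl bond to 4-methoxybenzyl alcohol 1 and trichloroethylene 2, by way of alkynyl ether 6. Chloromethyl ether 11 comes from 1.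

## Roads not taken

**Alternative 1: pinacol macrocyclisation across C8–C9.** The cut is C8–C9. In the forward step SmI2 reduces the two aldehydes of dialdehyde A1 to ketyls that couple to the ten-membered cis-8,9-diol A2.
- Merits: the ring and both carbinols arise together and the diol comes directly, without inversion at C8. In this respect the route is better than the chosen plan, whose weakest late step is the opening of the 8,9-epoxide.
- Weak points: A1 must be assembled with C3, C6, C7 and C10 already in place by acyclic methods. The C9 aldehyde bears an α-silyloxy group that SmI2 can cleave reductively. The sense of the new diol relative to C7 and C10 is not secured. The lactone still needs α-methylenation and the dithiane needs removal on a polyfunctional macrocycle.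
- Comparison: the chosen plan takes C6, C7 and C8 from a chiral-pool six-membered ring, sets C10 by a sigmatropic transfer, and makes the ring without an end-to-end closure.

**Alternative 2: Nozaki–Hiyama–Kishi closure of C5–C6.** The cut is C5–C6. CrCl2 with catalytic NiCl2 converts the Z-vinyl iodide of iodo aldehyde A3 into a vinylchromium species that adds to the C6 aldehyde, giving macrocyclic allylic alcohol A4.
- Merits: the coupling tolerates the ketone and the ester and keeps the alkene geometry. The tiglate and the C8–C10 stereotriad are complete before ring closure, so nothing delicate is done on the macrocycle. This is a real advantage over the chosen plan.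
- Weak points: the C6 aldehyde of A3 is α to C7, which is also allylic, so it is prone to epimerisation and to conjugation. The C6 carbinol configuration depends on a macrocyclic addition whose sense is not predictable. The ten-membered closure needs high dilution. The C7–C10 array must be built in the open chain.
- Comparison: the chosen plan fixes C6 on a cyclohexene, anti to the C7 branch, and has the ring strain paid by a charge-accelerated rearrangement.

**Alternative 3: [2,3]-Wittig ring contraction.** The cut is C6–C7. Tin–lithium exchange at C6 of the thirteen-membered diallylic ether A5 triggers the shift. C6–C7 forms, O–C13 breaks and C11=C13 becomes the exocyclic methylene of A6. A5 is drawn with the 6-stannane configuration and the alkene geometry that inversion at the carbanion and an anti-selective shift would require.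
- Merits: one step gives the C6 hydroxyl, the C7 centre and the exo-methylene, which is the whole lactone precursor. A thirteen-membered ether is easier to close than a ten-membered carbocycle. For the lactone region this is more direct than the two early oxidations of carvone in the chosen plan.
- Weak points: A5 is itself a long synthesis with the C8–C10 triad and a defined α-stannyl ether. The transfer of configuration in a macrocyclic [2,3] shift and the competition of the [1,2] shift are uncertain. The dithiane and acetonide add protecting-group steps.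
- Comparison: the chosen plan obtains the same C6/C7/C11 pattern from carvone in five short steps and spends its key step on the ring and on C10.

Key step: step 16

## Route

Remark: germacrane numbering (C1–C15) of the target is used for all intermediates. PMB = 4-methoxybenzyl, PMBM = (4-methoxybenzyloxy)methyl, TBS = tert-butyldimethylsilyl, TMS = trimethylsilyl. The C1 configuration of 34–38 is erased when C1 becomes the ketone. Lactol 44 is drawn without configuration at C12 because both anomers converge. The cyclopentadienyl rings of 7 are drawn σ-bonded.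

Step 1
Reactants: 1 4-methoxybenzyl alcohol; 2 trichloroethylene
Product: 4 (E)-dichlorovinyl 4-methoxybenzyl ether, via potassium 4-methoxybenzyl oxide 3 (not isolated)
Conditions: KH, THF, 0 °C; then 2, −50 °C to rt
Reagents that add atoms: trichloroethylene (2), ClC=C(Cl)Cl
Why: Addition–elimination of an alkoxide on trichloroethylene is the standard entry to dichlorovinyl ethers and hence to alkynyl ethers; the alkene geometry is irrelevant because both chlorines are lost in step 2.

Step 2
Reactants: 4 (E)-dichlorovinyl 4-methoxybenzyl ether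
Product: 6 ethynyl 4-methoxybenzyl ether, via lithium alkynyl ether 5 (not isolated)
Conditions: n-BuLi (2.2 equiv), Et2O, −78 to −40 °C; MeOH, −78 °C
Reagents that add atoms: none
Why: Dehydrochlorination followed by chlorine–lithium exchange gives the lithium alkynyl ether, which is protonated cold; the product is kept below room temperature and used at once because benzylic alkynyl ethers rearrange on warming.

Step 3
Reactants: 6 ethynyl 4-methoxybenzyl ether
Product: 8 (E)-1-iodo-2-(4-methoxybenzyloxy)ethene, via alkenylzirconocene 7 (not isolated)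
Conditions: Cp2Zr(H)Cl, THF, rt; I2, 0 °C
Reagents that add atoms: iodine, II
Why: Hydrozirconation adds H and Zr syn with the metal on the terminal carbon, and iodinolysis proceeds with retention, so the E iodide should form as a single isomer.

Step 4
Reactants: 1 4-methoxybenzyl alcohol
Product: 10 4-methoxybenzyl (methylthio)methyl ether, via sodium 4-methoxybenzyl oxide 9 (not isolated)
Conditions: NaH, THF, 0 °C; MeSCH2Cl, NaI (cat.), rt
Reagents that add atoms: chloromethyl methyl sulfide, CSCCl
Why: Williamson etherification with an α-chloro sulfide.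

Step 5
Reactants: 10 4-methoxybenzyl (methylthio)methyl ether
Product: 11 chloromethyl 4-methoxybenzyl ether (PMBM chloride)
Conditions: SO2Cl2, CH2Cl2, −78 °C; used crude
Reagents that add atoms: sulfuryl chloride, O=S(=O)(Cl)Cl
Why: Chlorinolysis of an O,S-acetal is the established preparation of alkoxymethyl chlorides; at −78 °C the electron-rich arene and the benzylic ether should be spared.

Step 6
Reactants: 12 (S)-(+)-carvone
Product: 13 (S)-5-(3-hydroxyprop-1-en-2-yl)-2-methylcyclohex-2-en-1-one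
Conditions: SeO2 (cat.), t-BuOOH, CH2Cl2, rt
Reagents that add atoms: selenium dioxide, O=[Se]=O; tert-butyl hydroperoxide (reoxidant), CC(C)(C)OO
Why: Selenium dioxide allylic oxidation (ene reaction then [2,3] shift) attacks the methyl group of the electron-rich 1,1-disubstituted alkene; the electron-poor enone alkene does not react, and C7 is untouched.

Step 7
Reactants: 13 (S)-5-(3-hydroxyprop-1-en-2-yl)-2-methylcyclohex-2-en-1-one
Product: 14 (S)-5-[3-(TBS-oxy)prop-1-en-2-yl]-2-methylcyclohex-2-en-1-one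
Conditions: TBSCl, imidazole, DMF, rt
Reagents that add atoms: tert-butyldimethylsilyl chloride, CC(C)(C)[Si](C)(C)Cl
Why: Silylation of a primary allylic alcohol.

Step 8
Reactants: 14 (S)-5-[3-(TBS-oxy)prop-1-en-2-yl]-2-methylcyclohex-2-en-1-one
Product: 16 (5R)-2-methyl-5-[3-(TBS-oxy)prop-1-en-2-yl]-1-(trimethylsilyloxy)cyclohexa-1,3-diene, via magnesium dienolate 15 (not isolated)
Conditions: MeMgBr, FeCl3 (cat.), Et2O, −20 °C; then TMSCl, Et3N, HMPA
Reagents that add atoms: chlorotrimethylsilane, C[Si](C)(C)Cl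
Why: Iron-catalysed methylmagnesium bromide acts as a base and gives the through-conjugated (γ-deprotonated) dienolate of cyclohexenones that also have α′-hydrogens; O-silylation fixes the linear dienol ether needed for γ-oxygenation.

Step 9
Reactants: 16 (5R)-2-methyl-5-[3-(TBS-oxy)prop-1-en-2-yl]-1-(trimethylsilyloxy)cyclohexa-1,3-diene
Product: 20 (4R,5S)-4-hydroxy-2-methyl-5-[3-(TBS-oxy)prop-1-en-2-yl]cyclohex-2-en-1-one, via endoperoxide 17 (not isolated), via silyl peroxide 18 (not isolated), via trimethylsilyl ether 19 (not isolated)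
Conditions: O2, hν, tetraphenylporphyrin (cat.), CH2Cl2, −78 °C; PPh3; then MeOH, citric acid, 0 °C
Reagents that add atoms: dioxygen, O=O
Why: Singlet oxygen adds [4+2] to the s-cis silyloxydiene on the face anti to the C7 side chain; silyl transfer opens the endoperoxide to the γ-silylperoxy enone, which PPh3 reduces and methanol desilylates. The new C6–O bond is therefore trans to the C7 branch (6R), and the cycloaddition is γ-specific where a peracid could attack the α-carbon.

Step 10
Reactants: 20 (4R,5S)-4-hydroxy-2-methyl-5-[3-(TBS-oxy)prop-1-en-2-yl]cyclohex-2-en-1-one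
Product: 21 (4R,5S)-4-(TBS-oxy)-2-methyl-5-[3-(TBS-oxy)prop-1-en-2-yl]cyclohex-2-en-1-one
Conditions: TBSCl, imidazole, DMF, rt
Reagents that add atoms: tert-butyldimethylsilyl chloride, CC(C)(C)[Si](C)(C)Cl
Why: Silylation of the secondary allylic alcohol; the γ-silyloxy enone has no β-leaving group and is stable to the enolate chemistry that follows.

Step 11
Reactants: 21 (4R,5S)-4-(TBS-oxy)-2-methyl-5-[3-(TBS-oxy)prop-1-en-2-yl]cyclohex-2-en-1-one; 22 allyl bromide
Product: 24 (4R,5S,6R)-6-allyl-4-(TBS-oxy)-2-methyl-5-[3-(TBS-oxy)prop-1-en-2-yl]cyclohex-2-en-1-one, via lithium enolate 23 (not isolated)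
Conditions: LDA, THF, −78 °C; then 22, DMPU, −78 to −40 °C
Reagents that add atoms: allyl bromide (22), C=CCBr
Why: Kinetic α′-deprotonation gives the cross-conjugated enolate, which is alkylated anti to the adjacent C7 substituent, as is usual for carvone enolates; this sets C8 trans to the C7 branch, with all three ring substituents pseudo-equatorial.

Step 12
Reactants: 24 (4R,5S,6R)-6-allyl-4-(TBS-oxy)-2-methyl-5-[3-(TBS-oxy)prop-1-en-2-yl]cyclohex-2-en-1-one
Product: 25 (4R,5S,6R)-4-(TBS-oxy)-2-methyl-6-(2-oxopropyl)-5-[3-(TBS-oxy)prop-1-en-2-yl]cyclohex-2-en-1-one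
Conditions: PdCl2 (cat.), CuCl, O2, DMF/H2O, rt
Reagents that add atoms: water, O
Why: Wacker oxidation converts the monosubstituted alkene into the methyl ketone; the 1,1-disubstituted and trisubstituted alkenes are inert under these conditions.

Step 13
Reactants: 25 (4R,5S,6R)-4-(TBS-oxy)-2-methyl-6-(2-oxopropyl)-5-[3-(TBS-oxy)prop-1-en-2-yl]cyclohex-2-en-1-one
Product: 26 (4R,5S,6S)-4-(TBS-oxy)-2-methyl-5-[3-(TBS-oxy)prop-1-en-2-yl]-6-[(Z)-2-(trimethylsilyloxy)prop-1-enyl]cyclohex-2-en-1-one
Conditions: TMSCl, NaI, Et3N, MeCN, rt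
Reagents that add atoms: chlorotrimethylsilane, C[Si](C)(C)Cl
Why: Enol silylation with iodotrimethylsilane made in situ gives the more substituted enol ether of a methyl ketone, with Z geometry because allylic strain disfavours C8 cis to the methyl; no free enolate is formed, so the 1,4-diketone cannot undergo aldol closure. The hindered enone, which has only a tertiary α′-hydrogen, should not react; minor regio- and stereoisomers are expected and are to be removed here or after step 15.

Step 14
Reactants: 26 (4R,5S,6S)-4-(TBS-oxy)-2-methyl-5-[3-(TBS-oxy)prop-1-en-2-yl]-6-[(Z)-2-(trimethylsilyloxy)prop-1-enyl]cyclohex-2-en-1-one; 8 (E)-1-iodo-2-(4-methoxybenzyloxy)ethene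
Product: 29 (1S,4R,5S,6S)-4-(TBS-oxy)-1-[(E)-2-(PMB-oxy)vinyl]-2-methyl-5-[3-(TBS-oxy)prop-1-en-2-yl]-6-[(Z)-2-(trimethylsilyloxy)prop-1-enyl]cyclohex-2-en-1-ol, via vinyllithium 27 (not isolated), via vinylcerium dichloride 28 (not isolated)
Conditions: 8, t-BuLi (2 equiv), Et2O, −78 °C; CeCl3, THF, −78 °C; then 26, −78 °C; pH 7 buffer
Reagents that add atoms: (E)-1-iodo-2-(4-methoxybenzyloxy)ethene (8), I/C=C/OCc1ccc(OC)cc1
Why: Organocerium 1,2-addition; the low basicity of the cerium reagent avoids enolisation at C8 and conjugate addition, and the silyl enol ether is inert at −78 °C. The bulky alkenyl nucleophile should enter along the equatorial trajectory, anti to the neighbouring C8 substituent, giving the trans-1,2-dialkenyl carbinol with the hydroxyl axial.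

Step 15
Reactants: 29 (1S,4R,5S,6S)-4-(TBS-oxy)-1-[(E)-2-(PMB-oxy)vinyl]-2-methyl-5-[3-(TBS-oxy)prop-1-en-2-yl]-6-[(Z)-2-(trimethylsilyloxy)prop-1-enyl]cyclohex-2-en-1-ol; 11 chloromethyl 4-methoxybenzyl ether
Product: 31 (1S,4R,5S,6S)-4-(TBS-oxy)-1-[(E)-2-(PMB-oxy)vinyl]-2-methyl-6-[(Z)-2-(PMBM-oxy)prop-1-enyl]-5-[3-(TBS-oxy)prop-1-en-2-yl]cyclohex-2-en-1-ol, via dilithium alkoxide enolate 30 (not isolated)
Conditions: MeLi (2.2 equiv), THF, 0 °C; then HMPA, 11 (1.0 equiv), −78 °C; NH4Cl aq
Reagents that add atoms: chloromethyl 4-methoxybenzyl ether (11), COc1ccc(COCCl)cc1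
Why: Methyllithium deprotonates the alcohol and then cleaves the silyl enol ether to the lithium enolate with its regio- and stereochemistry intact; a hard chloromethyl ether in HMPA alkylates the enolate on oxygen. The hindered tertiary lithium alkoxide should react much more slowly at −78 °C, and no carbonyl group is present to equilibrate the enolate.

Step 16
Reactants: 31 (1S,4R,5S,6S)-4-(TBS-oxy)-1-[(E)-2-(PMB-oxy)vinyl]-2-methyl-6-[(Z)-2-(PMBM-oxy)prop-1-enyl]-5-[3-(TBS-oxy)prop-1-en-2-yl]cyclohex-2-en-1-ol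
Product: 34 (1R,6R,7S,10S,4Z,8E)-6-(TBS-oxy)-1-(PMB-oxy)-10-(PMBM-oxy)-4,10-dimethyl-7-[3-(TBS-oxy)prop-1-en-2-yl]cyclodeca-4,8-dien-3-one, via potassium alkoxide 32 (not isolated), via potassium enolate 33 (not isolated)
Conditions: KH, 18-crown-6, THF, 0 °C to rt; AcOH, THF, −78 °C
Reagents that add atoms: none
Why: KH with 18-crown-6 gives the dissociated alkoxide 32, whose oxyanion weakens the C3–C8 bond; a concerted [3,3] shift through a chair forms C1–C10, breaks C3–C8 and gives enolate 33, which is protonated at C2 to the conjugated enone 34. The closest known reaction is the anionic oxy-Cope rearrangement of trans-1,2-dialkenylcyclohexanols to (E)-cyclodec-5-enones. The ten-membered ring arises by four-carbon ring expansion of the cyclohexene and not by end-to-end closure, and the cis C4=C5 alkene is carried over unchanged. C10 is set by suprafacial transfer from C8: with the C7–C8 bond pseudo-equatorial and the enol ether Z, C1 bonds to the face of C9=C10 from which C3 departs, giving 10S. C1 (1R) follows from the E geometry of the alkoxyvinyl group; it is erased later but is used in step 17. The step needs the chair to win over the boat and over the shift through the ring alkene: the trans-diequatorial alkenyl groups let both ring bonds lie pseudo-equatorial, which also gives the E C8=C9 alkene, whereas the competing shift needs a boat with an axial C8 alkenyl. Enolate 33 is a β-alkoxy enolate and is quenched at −78 °C to forestall loss of the C1 alkoxide.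

Step 17
Reactants: 34 (1R,6R,7S,10S,4Z,8E)-6-(TBS-oxy)-1-(PMB-oxy)-10-(PMBM-oxy)-4,10-dimethyl-7-[3-(TBS-oxy)prop-1-en-2-yl]cyclodeca-4,8-dien-3-one
Product: 35 (1R,3S,6R,7S,10S,4Z,8E)-6-(TBS-oxy)-1-(PMB-oxy)-10-(PMBM-oxy)-4,10-dimethyl-7-[3-(TBS-oxy)prop-1-en-2-yl]cyclodeca-4,8-dien-3-ol
Conditions: NaBH4, CeCl3·7H2O, MeOH, −78 °C
Reagents that add atoms: none
Why: Luche 1,2-reduction of the enone. Hydride should add to the outer face of the C3 carbonyl, and cerium bridging the carbonyl and the C1 ether oxygen favours the 1,3-syn alcohol, which for the 1R ether is 3S; the E alkoxyvinyl group was chosen in step 14 so that this relation is matched.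

Step 18
Reactants: 35 (1R,3S,6R,7S,10S,4Z,8E)-6-(TBS-oxy)-1-(PMB-oxy)-10-(PMBM-oxy)-4,10-dimethyl-7-[3-(TBS-oxy)prop-1-en-2-yl]cyclodeca-4,8-dien-3-ol
Product: 36 (1R,3S,6R,7S,10S,4Z,8E)-3,6-bis(TBS-oxy)-1-(PMB-oxy)-10-(PMBM-oxy)-4,10-dimethyl-7-[3-(TBS-oxy)prop-1-en-2-yl]cyclodeca-4,8-diene
Conditions: TBSOTf, 2,6-lutidine, CH2Cl2, −78 °C
Reagents that add atoms: tert-butyldimethylsilyl triflate, CC(C)(C)[Si](C)(C)OS(=O)(=O)C(F)(F)F
Why: Silylation of the secondary allylic alcohol; with excess lutidine at low temperature the acetal-type PMBM ether is not ionised.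

Step 19
Reactants: 36 (1R,3S,6R,7S,10S,4Z,8E)-3,6-bis(TBS-oxy)-1-(PMB-oxy)-10-(PMBM-oxy)-4,10-dimethyl-7-[3-(TBS-oxy)prop-1-en-2-yl]cyclodeca-4,8-diene
Product: 37 (1R,3S,6R,7S,10S,4Z,8E)-3,6-bis(TBS-oxy)-4,10-dimethyl-7-[3-(TBS-oxy)prop-1-en-2-yl]cyclodeca-4,8-diene-1,10-diol
Conditions: DDQ, CH2Cl2/pH 7 buffer, 0 °C
Reagents that add atoms: none
Why: DDQ oxidises both 4-methoxybenzylic positions; the PMB ether gives the C1 alcohol directly and the PMBM ether gives a hemiformal that loses formaldehyde to the C10 alcohol. Silyl ethers and alkenes are not affected.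

Step 20
Reactants: 37 (1R,3S,6R,7S,10S,4Z,8E)-3,6-bis(TBS-oxy)-4,10-dimethyl-7-[3-(TBS-oxy)prop-1-en-2-yl]cyclodeca-4,8-diene-1,10-diol
Product: 38 (1R,3S,6R,7R,8R,9S,10R,4Z)-8,9-epoxy-3,6-bis(TBS-oxy)-4,10-dimethyl-7-[3-(TBS-oxy)prop-1-en-2-yl]cyclodec-4-ene-1,10-diol
Conditions: VO(acac)2 (cat.), t-BuOOH, CH2Cl2, 0 °C
Reagents that add atoms: tert-butyl hydroperoxide, CC(C)(C)OO
Why: Vanadium-catalysed hydroxyl-directed epoxidation; C8=C9 is the only alkene with a free allylic hydroxyl. The oxygen is delivered syn to the C10 hydroxyl on the outer face of the E alkene, in the conformer with H7 and O10 eclipsing the double bond and the ring chain on the other face, which gives the 9S oxygen and the (8R) epoxide carbon.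

Step 21
Reactants: 38 (1R,3S,6R,7R,8R,9S,10R,4Z)-8,9-epoxy-3,6-bis(TBS-oxy)-4,10-dimethyl-7-[3-(TBS-oxy)prop-1-en-2-yl]cyclodec-4-ene-1,10-diol
Product: 39 (3S,6R,7R,8R,9S,10S,4Z)-8,9-epoxy-10-hydroxy-3,6-bis(TBS-oxy)-4,10-dimethyl-7-[3-(TBS-oxy)prop-1-en-2-yl]cyclodec-4-en-1-one
Conditions: Dess–Martin periodinane, NaHCO3, CH2Cl2, 0 °C to rt
Reagents that add atoms: none
Why: Dess–Martin oxidation of the only secondary alcohol; the tertiary C10 hydroxyl and the epoxide are untouched. C1 is oxidised before the C9 hydroxyl exists, so no selectivity between the two is needed.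

Step 22
Reactants: 39 (3S,6R,7R,8R,9S,10S,4Z)-8,9-epoxy-10-hydroxy-3,6-bis(TBS-oxy)-4,10-dimethyl-7-[3-(TBS-oxy)prop-1-en-2-yl]cyclodec-4-en-1-one; 40 tiglic acid
Product: 41 (3S,6R,7R,8S,9S,10S,4Z)-9,10-dihydroxy-3,6-bis(TBS-oxy)-4,10-dimethyl-1-oxo-7-[3-(TBS-oxy)prop-1-en-2-yl]cyclodec-4-en-8-yl (E)-2-methylbut-2-enoate
Conditions: Ti(OiPr)4, 40, CH2Cl2, rt
Reagents that add atoms: tiglic acid (40), C/C=C(\C)C(=O)O
Why: Titanium tetraisopropoxide-mediated opening of a 2,3-epoxy alcohol by a carboxylic acid at the carbon remote from the carbinol (here C8). The C10 alkoxide and the epoxide oxygen chelate titanium, and the carboxylate attacks C8 with inversion, giving 8S while C9 keeps its oxygen; C9 is also neopentyl and so disfavoured for attack.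

Step 23
Reactants: 41 (3S,6R,7R,8S,9S,10S,4Z)-9,10-dihydroxy-3,6-bis(TBS-oxy)-4,10-dimethyl-1-oxo-7-[3-(TBS-oxy)prop-1-en-2-yl]cyclodec-4-en-8-yl (E)-2-methylbut-2-enoate
Product: 42 (3S,6R,7S,8S,9S,10S,4Z)-3,6,9,10-tetrahydroxy-7-(3-hydroxyprop-1-en-2-yl)-4,10-dimethyl-1-oxocyclodec-4-en-8-yl (E)-2-methylbut-2-enoate
Conditions: HF·pyridine, pyridine, THF, 0 °C to rt
Reagents that add atoms: none
Why: Buffered HF·pyridine removes the three silyl ethers under mildly acidic, non-basic conditions, which should spare the β-hydroxy ketone, the α-ketol and the tiglate.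

Step 24
Reactants: 42 (3S,6R,7S,8S,9S,10S,4Z)-3,6,9,10-tetrahydroxy-7-(3-hydroxyprop-1-en-2-yl)-4,10-dimethyl-1-oxocyclodec-4-en-8-yl (E)-2-methylbut-2-enoate
Product: 45 CNP0106709.2, via enal 43 (not isolated), via lactol 44 (not isolated)
Conditions: TEMPO (cat.), PhI(OAc)2, CH2Cl2, rt
Reagents that add atoms: none
Why: Oxoammonium oxidation is much faster for primary than for secondary alcohols; enal 43 is captured by the C6 hydroxyl as a five-membered lactol, which is oxidised to the lactone. The α-methylene lactone is thus formed in the last step and meets no nucleophile.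

## Compound list

1 | 4-methoxybenzyl alcohol | COc1ccc(CO)cc1 | starting material
2 | trichloroethylene | ClC=C(Cl)Cl | starting material
3 | potassium 4-methoxybenzyl oxide | [K+].[O-]Cc1ccc(OC)cc1 | intermediate
4 | (E)-1,2-dichlorovinyl 4-methoxybenzyl ether | Cl/C=C(/Cl)OCc1ccc(OC)cc1 | intermediate
5 | lithium (4-methoxybenzyloxy)acetylide | [Li]C#COCc1ccc(OC)cc1 | intermediate
6 | ethynyl 4-methoxybenzyl ether | C#COCc1ccc(OC)cc1 | intermediate
7 | chlorobis(cyclopentadienyl)[(E)-2-(4-methoxybenzyloxy)vinyl]zirconium | Cl[Zr](/C=C/OCc1ccc(OC)cc1)(C2C=CC=C2)C3C=CC=C3 | intermediate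
8 | (E)-1-iodo-2-(4-methoxybenzyloxy)ethene | I/C=C/OCc1ccc(OC)cc1 | intermediate
9 | sodium 4-methoxybenzyl oxide | [Na+].[O-]Cc1ccc(OC)cc1 | intermediate
10 | 4-methoxybenzyl (methylthio)methyl ether | COc1ccc(COCSC)cc1 | intermediate
11 | chloromethyl 4-methoxybenzyl ether (PMBM chloride) | COc1ccc(COCCl)cc1 | intermediate
12 | (S)-(+)-carvone | CC1=CC[C@@H](CC1=O)C(C)=C | starting material
13 | (S)-5-(3-hydroxyprop-1-en-2-yl)-2-methylcyclohex-2-en-1-one | O=C1C(C)=CC[C@H](C(=C)CO)C1 | intermediate
14 | (S)-5-[3-(TBS-oxy)prop-1-en-2-yl]-2-methylcyclohex-2-en-1-one | O=C1C(C)=CC[C@H](C(=C)CO[Si](C)(C)C(C)(C)C)C1 | intermediate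
15 | bromomagnesium through-conjugated dienolate of 14 | Br[Mg]OC1=C(C)C=C[C@H](C(=C)CO[Si](C)(C)C(C)(C)C)C1 | intermediate
16 | (5R)-2-methyl-5-[3-(TBS-oxy)prop-1-en-2-yl]-1-(trimethylsilyloxy)cyclohexa-1,3-diene | C[Si](C)(C)OC1=C(C)C=C[C@H](C(=C)CO[Si](C)(C)C(C)(C)C)C1 | intermediate
17 | 2,3-dioxabicyclo[2.2.2]oct-5-ene endoperoxide of 16, peroxide bridge anti to the C7 side chain | C[Si](C)(C)O[C@]1(OO2)C(C)=C[C@@H]2[C@H](C(=C)CO[Si](C)(C)C(C)(C)C)C1 | intermediate
18 | (4R,5S)-2-methyl-5-[3-(TBS-oxy)prop-1-en-2-yl]-4-(trimethylsilylperoxy)cyclohex-2-en-1-one | O=C1C(C)=C[C@@H](OO[Si](C)(C)C)[C@H](C(=C)CO[Si](C)(C)C(C)(C)C)C1 | intermediate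
19 | (4R,5S)-2-methyl-5-[3-(TBS-oxy)prop-1-en-2-yl]-4-(trimethylsilyloxy)cyclohex-2-en-1-one | O=C1C(C)=C[C@@H](O[Si](C)(C)C)[C@H](C(=C)CO[Si](C)(C)C(C)(C)C)C1 | intermediate
20 | (4R,5S)-4-hydroxy-2-methyl-5-[3-(TBS-oxy)prop-1-en-2-yl]cyclohex-2-en-1-one | O=C1C(C)=C[C@@H](O)[C@H](C(=C)CO[Si](C)(C)C(C)(C)C)C1 | intermediate
21 | (4R,5S)-4-(TBS-oxy)-2-methyl-5-[3-(TBS-oxy)prop-1-en-2-yl]cyclohex-2-en-1-one | O=C1C(C)=C[C@@H](O[Si](C)(C)C(C)(C)C)[C@H](C(=C)CO[Si](C)(C)C(C)(C)C)C1 | intermediate
22 | allyl bromide | C=CCBr | starting material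
23 | lithium cross-conjugated (C3=C8) enolate of 21 | [Li]OC1=C[C@@H](C(=C)CO[Si](C)(C)C(C)(C)C)[C@H](O[Si](C)(C)C(C)(C)C)C=C1C | intermediate
24 | (4R,5S,6R)-6-allyl-4-(TBS-oxy)-2-methyl-5-[3-(TBS-oxy)prop-1-en-2-yl]cyclohex-2-en-1-one | O=C1C(C)=C[C@@H](O[Si](C)(C)C(C)(C)C)[C@H](C(=C)CO[Si](C)(C)C(C)(C)C)[C@H]1CC=C | intermediate
25 | (4R,5S,6R)-4-(TBS-oxy)-2-methyl-6-(2-oxopropyl)-5-[3-(TBS-oxy)prop-1-en-2-yl]cyclohex-2-en-1-one | O=C1C(C)=C[C@@H](O[Si](C)(C)C(C)(C)C)[C@H](C(=C)CO[Si](C)(C)C(C)(C)C)[C@H]1CC(C)=O | intermediate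
26 | (4R,5S,6S)-4-(TBS-oxy)-2-methyl-5-[3-(TBS-oxy)prop-1-en-2-yl]-6-[(Z)-2-(trimethylsilyloxy)prop-1-enyl]cyclohex-2-en-1-one | O=C1C(C)=C[C@@H](O[Si](C)(C)C(C)(C)C)[C@H](C(=C)CO[Si](C)(C)C(C)(C)C)[C@H]1/C=C(/C)O[Si](C)(C)C | intermediate
27 | (E)-2-(4-methoxybenzyloxy)vinyllithium | [Li]/C=C/OCc1ccc(OC)cc1 | intermediate
28 | dichloro[(E)-2-(4-methoxybenzyloxy)vinyl]cerium | Cl[Ce](Cl)/C=C/OCc1ccc(OC)cc1 | intermediate
29 | (1S,4R,5S,6S)-4-(TBS-oxy)-1-[(E)-2-(PMB-oxy)vinyl]-2-methyl-5-[3-(TBS-oxy)prop-1-en-2-yl]-6-[(Z)-2-(trimethylsilyloxy)prop-1-enyl]cyclohex-2-en-1-ol | O[C@@]1(/C=C/OCc2ccc(OC)cc2)C(C)=C[C@@H](O[Si](C)(C)C(C)(C)C)[C@H](C(=C)CO[Si](C)(C)C(C)(C)C)[C@H]1/C=C(/C)O[Si](C)(C)C | intermediate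
30 | dilithium alkoxide (Z)-enolate derived from 29 | [Li]O[C@@]1(/C=C/OCc2ccc(OC)cc2)C(C)=C[C@@H](O[Si](C)(C)C(C)(C)C)[C@H](C(=C)CO[Si](C)(C)C(C)(C)C)[C@H]1/C=C(/C)O[Li] | intermediate
31 | (1S,4R,5S,6S)-4-(TBS-oxy)-1-[(E)-2-(PMB-oxy)vinyl]-2-methyl-6-[(Z)-2-(PMBM-oxy)prop-1-enyl]-5-[3-(TBS-oxy)prop-1-en-2-yl]cyclohex-2-en-1-ol | O[C@@]1(/C=C/OCc2ccc(OC)cc2)C(C)=C[C@@H](O[Si](C)(C)C(C)(C)C)[C@H](C(=C)CO[Si](C)(C)C(C)(C)C)[C@H]1/C=C(/C)OCOCc3ccc(OC)cc3 | intermediate
32 | potassium alkoxide of 31 | [K+].[O-][C@@]1(/C=C/OCc2ccc(OC)cc2)C(C)=C[C@@H](O[Si](C)(C)C(C)(C)C)[C@H](C(=C)CO[Si](C)(C)C(C)(C)C)[C@H]1/C=C(/C)OCOCc3ccc(OC)cc3 | intermediate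
33 | potassium C2=C3 enolate of 34 (C4 trans to C1) | [K+].CC(C)(C)[Si](C)(C)O[C@@H]1/C=C(/C)\C([O-])=C\[C@@H](OCc2ccc(OC)cc2)[C@@](C)(OCOCc3ccc(OC)cc3)/C=C/[C@H]1C(=C)CO[Si](C)(C)C(C)(C)C | intermediate
34 | (1R,6R,7S,10S,4Z,8E)-6-(TBS-oxy)-1-(PMB-oxy)-10-(PMBM-oxy)-4,10-dimethyl-7-[3-(TBS-oxy)prop-1-en-2-yl]cyclodeca-4,8-dien-3-one | CC(C)(C)[Si](C)(C)O[C@@H]1/C=C(/C)C(=O)C[C@@H](OCc2ccc(OC)cc2)[C@@](C)(OCOCc3ccc(OC)cc3)/C=C/[C@H]1C(=C)CO[Si](C)(C)C(C)(C)C | intermediate
35 | (1R,3S,6R,7S,10S,4Z,8E)-6-(TBS-oxy)-1-(PMB-oxy)-10-(PMBM-oxy)-4,10-dimethyl-7-[3-(TBS-oxy)prop-1-en-2-yl]cyclodeca-4,8-dien-3-ol | CC(C)(C)[Si](C)(C)O[C@@H]1/C=C(/C)[C@@H](O)C[C@@H](OCc2ccc(OC)cc2)[C@@](C)(OCOCc3ccc(OC)cc3)/C=C/[C@H]1C(=C)CO[Si](C)(C)C(C)(C)C | intermediate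
36 | (1R,3S,6R,7S,10S,4Z,8E)-3,6-bis(TBS-oxy)-1-(PMB-oxy)-10-(PMBM-oxy)-4,10-dimethyl-7-[3-(TBS-oxy)prop-1-en-2-yl]cyclodeca-4,8-diene | CC(C)(C)[Si](C)(C)O[C@@H]1/C=C(/C)[C@@H](O[Si](C)(C)C(C)(C)C)C[C@@H](OCc2ccc(OC)cc2)[C@@](C)(OCOCc3ccc(OC)cc3)/C=C/[C@H]1C(=C)CO[Si](C)(C)C(C)(C)C | intermediate
37 | (1R,3S,6R,7S,10S,4Z,8E)-3,6-bis(TBS-oxy)-4,10-dimethyl-7-[3-(TBS-oxy)prop-1-en-2-yl]cyclodeca-4,8-diene-1,10-diol | CC(C)(C)[Si](C)(C)O[C@@H]1/C=C(/C)[C@@H](O[Si](C)(C)C(C)(C)C)C[C@@H](O)[C@@](C)(O)/C=C/[C@H]1C(=C)CO[Si](C)(C)C(C)(C)C | intermediate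
38 | (1R,3S,6R,7R,8R,9S,10R,4Z)-8,9-epoxy-3,6-bis(TBS-oxy)-4,10-dimethyl-7-[3-(TBS-oxy)prop-1-en-2-yl]cyclodec-4-ene-1,10-diol | CC(C)(C)[Si](C)(C)O[C@@H]1/C=C(/C)[C@@H](O[Si](C)(C)C(C)(C)C)C[C@@H](O)[C@@](C)(O)[C@H]2O[C@@H]2[C@H]1C(=C)CO[Si](C)(C)C(C)(C)C | intermediate
39 | (3S,6R,7R,8R,9S,10S,4Z)-8,9-epoxy-10-hydroxy-3,6-bis(TBS-oxy)-4,10-dimethyl-7-[3-(TBS-oxy)prop-1-en-2-yl]cyclodec-4-en-1-one | CC(C)(C)[Si](C)(C)O[C@@H]1/C=C(/C)[C@@H](O[Si](C)(C)C(C)(C)C)CC(=O)[C@@](C)(O)[C@H]2O[C@@H]2[C@H]1C(=C)CO[Si](C)(C)C(C)(C)C | intermediate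
40 | tiglic acid | C/C=C(\C)C(=O)O | starting material
41 | (3S,6R,7R,8S,9S,10S,4Z)-9,10-dihydroxy-3,6-bis(TBS-oxy)-4,10-dimethyl-1-oxo-7-[3-(TBS-oxy)prop-1-en-2-yl]cyclodec-4-en-8-yl (E)-2-methylbut-2-enoate | CC(C)(C)[Si](C)(C)O[C@@H]1/C=C(/C)[C@@H](O[Si](C)(C)C(C)(C)C)CC(=O)[C@@](C)(O)[C@@H](O)[C@@H](OC(=O)/C(C)=C/C)[C@H]1C(=C)CO[Si](C)(C)C(C)(C)C | intermediate
42 | (3S,6R,7S,8S,9S,10S,4Z)-3,6,9,10-tetrahydroxy-7-(3-hydroxyprop-1-en-2-yl)-4,10-dimethyl-1-oxocyclodec-4-en-8-yl (E)-2-methylbut-2-enoate | O[C@@H]1/C=C(/C)[C@@H](O)CC(=O)[C@@](C)(O)[C@@H](O)[C@@H](OC(=O)/C(C)=C/C)[C@H]1C(=C)CO | intermediate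
43 | C12 enal of 42 (2-substituted acrolein on C7) | O[C@@H]1/C=C(/C)[C@@H](O)CC(=O)[C@@](C)(O)[C@@H](O)[C@@H](OC(=O)/C(C)=C/C)[C@H]1C(=C)C=O | intermediate
44 | 6,12-lactol of 43 (both C12 anomers) | C=C1C(O)O[C@@H]2/C=C(/C)[C@@H](O)CC(=O)[C@@](C)(O)[C@@H](O)[C@@H](OC(=O)/C(C)=C/C)[C@@H]12 | intermediate
45 | CNP0106709.2, (3S,6R,7S,8S,9S,10S,4Z)-3,9,10-trihydroxy-1-oxo-8-tigloyloxygermacra-4,11(13)-dien-12,6-olide | C=C1C(=O)O[C@@H]2/C=C(/C)[C@@H](O)CC(=O)[C@@](C)(O)[C@@H](O)[C@@H](OC(=O)/C(C)=C/C)[C@@H]12 | target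

## Step count and risk

Total step count: 24 (steps 1–3 make vinyl iodide 8, steps 4–5 make chloromethyl ether 11, steps 6–24 are the main line).
Longest linear sequence: 19 steps, from (S)-carvone 12 to 45 (steps 6–24).

Least certain steps:

**Step 16 (key step).** The most likely failure is loss of the C1 alkoxide from enolate 33. The enolate is β-alkoxy and is formed as a crown-ether-separated potassium salt, so elimination to the cross-conjugated dienone can compete before the quench. Bond formation between the oxygenated C1 and the fully substituted C10 is also slower than in unsubstituted cases, which prolongs the life of the enolate.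
Fallback: the rearrangement is run without an anion. Carbinol 31 is silylated with N-(trimethylsilyl)imidazole to the trimethylsilyl ether F1. Heating F1 in toluene at about 180 °C in a sealed, base-washed vessel should give, through the same chair, the ten-membered silyl enol ether F2 (a neutral siloxy-Cope rearrangement, which never generates an enolate). Desilylation of F2 with buffered fluoride (TBAF, AcOH, THF, −78 °C) protonates C2 and returns enone 34.

**Step 22.** The opening must invert C8 of a trans-fused epoxide in a ten-membered ring. The backside of C8 is screened by C6 and by the ring chain, so slow reaction, transannular participation or hydride shift under Lewis acid activation can take over.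
Fallback: the C8 oxygen is introduced first with the wrong configuration and inverted on a flexible diol. Diol 37 is oxidised with Dess–Martin periodinane to hydroxy ketone F4. Hydroxyl-directed syn-dihydroxylation with OsO4·TMEDA (CH2Cl2, −78 °C, then aqueous Na2SO3) should give the 8-epi triol F5, with C9 already correct. Mitsunobu esterification with tiglic acid 40 (PPh3, DIAD) at the less hindered C8 hydroxyl, with inversion, gives tiglate 41. The C9 hydroxyl is neopentyl and the C10 hydroxyl tertiary, so neither should react.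

**Step 15.** The most likely failure is alkylation of the tertiary alkoxide oxygen, or C-alkylation of the enolate, by the chloromethyl ether. The result would be a protected carbinol that cannot rearrange. Any regio- or stereoisomeric enol ether carried over from step 13 also surfaces here.
Fallback: the enol ether is exchanged before the alkoxide exists. Silyl enol ether 26 is treated with tetrabutylammonium difluorotriphenylsilicate and chloride 11 (THF, −78 °C) to give, through the ammonium enolate, the PMBM enol ether ketone F3. Addition of vinylcerium reagent 28 to F3 as in step 14 then gives carbinol 31 directly.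

**Step 17.** The most likely failure is poor facial selectivity. The sense of hydride delivery to a ten-membered enone depends on a conformational preference that is argued here, not known, and chelation by the C1 ether may not dominate in methanol.
Fallback: substrate control is replaced by reagent control. Enone 34 is reduced with (R)-2-methyl-CBS-oxazaborolidine and catecholborane (toluene, −78 °C), the alkenyl group acting as the large substituent, to give 35. This route makes no compound outside the list (F0).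

**Step 24.** The most likely failure is over-oxidation. The secondary allylic C3 hydroxyl of 42 can be oxidised in competition with the primary one, which would give a 1,3-diketone.
Fallback: C12 is oxidised while C3 and C6 are still silylated. Tiglate 41 is treated with PPTS in MeOH at 0 °C to free only the primary allylic alcohol F6. MnO2 (CH2Cl2) oxidises F6 to the enal F7, leaving the non-allylic C9 hydroxyl. Pinnick oxidation (NaClO2, NaH2PO4, 2-methyl-2-butene) gives the acrylic acid F8. HF·pyridine then removes the two remaining silyl ethers to the hydroxy acid F9, which should close spontaneously onto the C6 hydroxyl to give 45.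

## Further compounds

F1 | step 16 | trimethylsilyl ether of carbinol 31 | C[Si](C)(C)O[C@@]1(/C=C/OCc2ccc(OC)cc2)C(C)=C[C@@H](O[Si](C)(C)C(C)(C)C)[C@H](C(=C)CO[Si](C)(C)C(C)(C)C)[C@H]1/C=C(/C)OCOCc3ccc(OC)cc3
F2 | step 16 | C2=C3 trimethylsilyl enol ether of enone 34 | CC(C)(C)[Si](C)(C)O[C@@H]1/C=C(/C)\C(O[Si](C)(C)C)=C\[C@@H](OCc2ccc(OC)cc2)[C@@](C)(OCOCc3ccc(OC)cc3)/C=C/[C@H]1C(=C)CO[Si](C)(C)C(C)(C)C
F3 | step 15 | (4R,5S,6S)-4-(TBS-oxy)-2-methyl-6-[(Z)-2-(PMBM-oxy)prop-1-enyl]-5-[3-(TBS-oxy)prop-1-en-2-yl]cyclohex-2-en-1-one | O=C1C(C)=C[C@@H](O[Si](C)(C)C(C)(C)C)[C@H](C(=C)CO[Si](C)(C)C(C)(C)C)[C@H]1/C=C(/C)OCOCc2ccc(OC)cc2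
F0 | step 17 | none | none
F4 | step 22 | (3S,6R,7S,10S,4Z,8E)-10-hydroxy-3,6-bis(TBS-oxy)-4,10-dimethyl-7-[3-(TBS-oxy)prop-1-en-2-yl]cyclodeca-4,8-dien-1-one | CC(C)(C)[Si](C)(C)O[C@@H]1/C=C(/C)[C@@H](O[Si](C)(C)C(C)(C)C)CC(=O)[C@@](C)(O)/C=C/[C@H]1C(=C)CO[Si](C)(C)C(C)(C)C
F5 | step 22 | 8-epi-8,9,10-triol: 8,9,10-trihydroxy-3,6-bis(TBS-oxy)-4,10-dimethyl-7-[3-(TBS-oxy)prop-1-en-2-yl]cyclodec-4-en-1-one | CC(C)(C)[Si](C)(C)O[C@@H]1/C=C(/C)[C@@H](O[Si](C)(C)C(C)(C)C)CC(=O)[C@@](C)(O)[C@@H](O)[C@H](O)[C@H]1C(=C)CO[Si](C)(C)C(C)(C)C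
F6 | step 24 | C12 primary alcohol of 41 (3,6-bis-TBS ether) | CC(C)(C)[Si](C)(C)O[C@@H]1/C=C(/C)[C@@H](O[Si](C)(C)C(C)(C)C)CC(=O)[C@@](C)(O)[C@@H](O)[C@@H](OC(=O)/C(C)=C/C)[C@H]1C(=C)CO
F7 | step 24 | C12 enal (3,6-bis-TBS ether) | CC(C)(C)[Si](C)(C)O[C@@H]1/C=C(/C)[C@@H](O[Si](C)(C)C(C)(C)C)CC(=O)[C@@](C)(O)[C@@H](O)[C@@H](OC(=O)/C(C)=C/C)[C@H]1C(=C)C=O
F8 | step 24 | C12 acrylic acid (3,6-bis-TBS ether) | CC(C)(C)[Si](C)(C)O[C@@H]1/C=C(/C)[C@@H](O[Si](C)(C)C(C)(C)C)CC(=O)[C@@](C)(O)[C@@H](O)[C@@H](OC(=O)/C(C)=C/C)[C@H]1C(=C)C(=O)O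
F9 | step 24 | 3,6,9,10-tetrahydroxy C12 acid (seco acid of 45) | O[C@@H]1/C=C(/C)[C@@H](O)CC(=O)[C@@](C)(O)[C@@H](O)[C@@H](OC(=O)/C(C)=C/C)[C@H]1C(=C)C(=O)O
A1 | alternative 1 | C8,C9-dialdehyde with the saturated 6,12-lactone, 1-dithiane, 3-OTBS, 10-OTES | O=C[C@H]1CC(=O)O[C@@H]1/C=C(/C)[C@@H](O[Si](C)(C)C(C)(C)C)CC2(SCCCS2)[C@@](C)(O[Si](CC)(CC)CC)C=O
A2 | alternative 1 | ten-membered cis-8,9-diol | C1C(=O)O[C@@H]2/C=C(/C)[C@@H](O[Si](C)(C)C(C)(C)C)CC3(SCCCS3)[C@@](C)(O[Si](CC)(CC)CC)[C@@H](O)[C@@H](O)[C@@H]12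
A3 | alternative 2 | Z-vinyl iodide (C5) / C6 aldehyde with the tiglate and the 9,10-acetonide in place | I/C=C(/C)[C@@H](O[Si](C)(C)C(C)(C)C)CC(=O)[C@@](C)(OC1(C)C)[C@@H](O1)[C@@H](OC(=O)/C(C)=C/C)[C@H](C=O)C(=C)CO[Si](CC)(CC)CC
A4 | alternative 2 | ten-membered C6 allylic alcohol | O[C@@H]1/C=C(/C)[C@@H](O[Si](C)(C)C(C)(C)C)CC(=O)[C@@](C)(OC2(C)C)[C@@H](O2)[C@@H](OC(=O)/C(C)=C/C)[C@H]1C(=C)CO[Si](CC)(CC)CC
A5 | alternative 3 | thirteen-membered diallylic ether with the C6 tributylstannane | CCCC[Sn](CCCC)(CCCC)[C@@H]1/C=C(/C)[C@@H](O[Si](C)(C)C(C)(C)C)CC2(SCCCS2)[C@@](C)(OC3(C)C)[C@@H](O3)[C@@H](OCc4ccc(OC)cc4)/C=C(/CO1)CO[Si](C)(C)C(C)(C)C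
A6 | alternative 3 | ten-membered carbocycle with C6 hydroxyl and C7 2-propenyl branch | O[C@@H]1/C=C(/C)[C@@H](O[Si](C)(C)C(C)(C)C)CC2(SCCCS2)[C@@](C)(OC3(C)C)[C@@H](O3)[C@@H](OCc4ccc(OC)cc4)[C@H]1C(=C)CO[Si](C)(C)C(C)(C)C
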